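Rings are lettered A–F from the 2,4,6-trihydroxyphenoxy end. All are oxygen-rich, so their carbons are poor electrophiles; worst are the ethers from the di-ortho-substituted oxygens of rings A and C to C1 of the pentaoxygenated rings B and D. Each is disconnected, with the adjacent C6–OH, to one dearomatised reagent, the o-quinone diazide of 2,3,4-trimethoxyphenol. Its rhodium carbenoid reverses the polarity of a phenol ortho carbon and inserts into the O–H of a 2,6-dimethoxyphenol: one operation forms the hindered ArO–C1 bond, aromatises ring B (or D) and unveils only the C6 hydroxyl, the next linking oxygen. Two such diads and an E–F bromide are then joined at unhindered carbons.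

Key step: step 3

Remark on the chemistry: the target has no stereocentre and no configurationally stable axis, so it is achiral and needs no stereocontrol; in rings B and D, C1 carries the ether oxygen towards ring A (or C), C2 is H, C3–C5 carry OH and C6 carries the ether oxygen towards ring C (or E); in rings C and E, C1 carries the oxygen from ring B (or D) and C4 the oxygen to ring D (or F).

**Step 1**
Reactants: 1 2,3,4-trimethoxyphenol
Product: 3 6-amino-2,3,4-trimethoxyphenol, via azo dye 2 (not isolated)
Conditions: sulfanilic acid, NaNO2, aq HCl, 0 °C (forms 4-diazoniobenzenesulfonate); add to 1 in aq NaOH, 0–5 °C; then Na2S2O4, 50 °C, under N2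
Reagents that add atoms: sodium nitrite, [Na+].[O-]N=O
Why: Azo coupling of the phenoxide at C6, its only free ortho position (para is blocked by OMe), followed by dithionite cleavage of the N=N bond is the classical o-aminophenol synthesis and avoids nitric acid, which would oxidise this p-methoxyphenol to a quinone; the amino nitrogen is the nitrite-derived terminal nitrogen of the diazonium ion.

**Step 2**
Reactants: 3 6-amino-2,3,4-trimethoxyphenol
Product: 4 6-diazo-2,3,4-trimethoxycyclohexa-2,4-dien-1-one (o-quinone diazide)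
Conditions: NaNO2, 2 M HCl, 0 °C; then NaHCO3 to pH 7, CH2Cl2 extraction in the dark; used as a cold solution
Reagents that add atoms: sodium nitrite, [Na+].[O-]N=O
Why: Diazotisation of an o-aminophenol and deprotonation of the resulting hydroxy-diazonium ion is the standard route to o-quinone diazides, and the three methoxy groups should stabilise the zwitterion.

**Step 3**
Reactants: 4 6-diazo-2,3,4-trimethoxycyclohexa-2,4-dien-1-one; 5 4-bromo-2,6-dimethoxyphenol
Product: 6 6-(4-bromo-2,6-dimethoxyphenoxy)-2,3,4-trimethoxyphenol (C–D diad; Br on ring C C1, free OH on ring D C6)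
Conditions: Rh2(OAc)4 (2 mol%), 5 (3 equiv), CH2Cl2, 25 °C, dark, 4 added over 4 h
Reagents that add atoms: none
Why: Proposed new method: Rh2(OAc)4 should expel N2 from 4 to give an electrophilic o-quinoid (α-oxo) carbenoid at C6; the hydroxyl oxygen of 5 attacks it to give an aryloxonium ylide, and a 1,4-proton shift to the neighbouring oxygen delivers the o-aryloxyphenol directly, driven by aromatisation. The closest known reaction types are Rh(II)-catalysed O–H insertion of α-diazocarbonyl compounds into phenols and of benzo-fused o-quinone diazides into alcohols. No ring is closed and no stereocentre is formed; regiochemistry is fixed because the C–O bond can only form at the carbon that carried N2 and the hydroxyl can only appear on the former carbonyl carbon. The step needs O–H insertion to beat Wolff ring contraction (a free ketocarbene path, suppressed by carbenoid formation at 25 °C in the dark), azo coupling (excluded because both ortho positions and the para position of 5 are substituted) and arene C–H attack (the remaining C–H of 5 are meta to OH and next to Br). It also needs single insertion, since 6 is itself a phenol: 5 is cheap and used in threefold excess with slow addition of 4, and the new hydroxyl of 6 is flanked by OMe and a di-ortho-substituted aryloxy group and is internally hydrogen-bonded.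

**Step 4**
Reactants: 6 6-(4-bromo-2,6-dimethoxyphenoxy)-2,3,4-trimethoxyphenol
Product: 7 1-(benzyloxy)-6-(4-bromo-2,6-dimethoxyphenoxy)-2,3,4-trimethoxybenzene
Conditions: BnBr, K2CO3, DMF, 40 °C
Reagents that add atoms: benzyl bromide, BrCc1ccccc1
Why: Williamson etherification masks the ring D hydroxyl so that 7 can act only as the aryl bromide partner in step 6.

**Step 5**
Reactants: 4 6-diazo-2,3,4-trimethoxycyclohexa-2,4-dien-1-one; 8 2,4,6-trimethoxyphenol
Product: 9 2,3,4-trimethoxy-6-(2,4,6-trimethoxyphenoxy)phenol (A–B diad; free OH on ring B C6)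
Conditions: Rh2(OAc)4 (2 mol%), 8 (3 equiv), CH2Cl2, 25 °C, dark, 4 added over 4 h
Reagents that add atoms: none
Why: Proposed new method: the same sequence as in step 3 (Rh carbenoid from 4, oxonium ylide with the hydroxyl of 8, 1,4-proton shift and aromatisation; closest known type Rh(II)-catalysed O–H insertion of α-diazocarbonyl compounds into phenols) should apply, with excess 8 and its fully substituted ortho and para positions guarding against double insertion and azo coupling.

**Step 6**
Reactants: 9 2,3,4-trimethoxy-6-(2,4,6-trimethoxyphenoxy)phenol; 7 1-(benzyloxy)-6-(4-bromo-2,6-dimethoxyphenoxy)-2,3,4-trimethoxybenzene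
Product: 10 1-(benzyloxy)-6-{2,6-dimethoxy-4-[2,3,4-trimethoxy-6-(2,4,6-trimethoxyphenoxy)phenoxy]phenoxy}-2,3,4-trimethoxybenzene (A–B–C–D benzyl ether)
Conditions: CuI (20 mol%), picolinic acid (40 mol%), K3PO4, DMSO, 100 °C
Reagents that add atoms: none
Why: Ullmann-type Cu(I) C–O coupling should form the ring B C6–O–ring C C1 bond because the hindered phenol of 9 meets a bromide carbon flanked by two hydrogens, the combination this ligand system tolerates.

**Step 7**
Reactants: 10 A–B–C–D benzyl ether
Product: 11 6-{2,6-dimethoxy-4-[2,3,4-trimethoxy-6-(2,4,6-trimethoxyphenoxy)phenoxy]phenoxy}-2,3,4-trimethoxyphenol (A–B–C–D phenol, free OH on ring D C6)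
Conditions: H2 (1 atm), 10% Pd/C, EtOAc–MeOH, rt
Reagents that add atoms: none
Why: Hydrogenolysis cleaves only the benzyl ether, since diaryl and methyl ethers are inert and no halogen remains.

**Step 8**
Reactants: 5 4-bromo-2,6-dimethoxyphenol; 12 3,4,5-trimethoxyphenylboronic acid
Product: 13 5-bromo-1,3-dimethoxy-2-(3,4,5-trimethoxyphenoxy)benzene (E–F bromide)
Conditions: Cu(OAc)2 (20 mol%), pyridine (3 equiv), 4 Å MS, CH2Cl2, O2 (1 atm), rt
Reagents that add atoms: none
Why: Chan–Lam coupling arylates di-ortho-substituted phenols at room temperature under oxidative Cu(II) conditions that leave the aryl bromide untouched.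

**Step 9**
Reactants: 11 A–B–C–D phenol; 13 5-bromo-1,3-dimethoxy-2-(3,4,5-trimethoxyphenoxy)benzene
Product: 14 hexadeca-O-methyl ether of the target (rings A–F, sixteen OMe)
Conditions: CuI (30 mol%), picolinic acid (60 mol%), K3PO4, DMSO, 110 °C, 13 (1.5 equiv)
Reagents that add atoms: none
Why: A second Ullmann-type C–O coupling of the same kind as step 6 (hindered phenol, bromide carbon with two ortho hydrogens) should complete the chain by the ring D C6–O–ring E C1 bond.

**Step 10**
Reactants: 14 hexadeca-O-methyl ether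
Product: 15 target CNP0218077.0 (free hexadecaphenol)
Conditions: BBr3 (40 equiv), CH2Cl2, −78 °C to rt; then MeOH and degassed H2O under Ar; reversed-phase purification with exclusion of air
Reagents that add atoms: none
Why: Lewis-acid demethylation with BBr3 cleaves aryl methyl ethers by bromide attack on the O-methyl carbon, while diaryl ether C–O bonds, which offer no sp3 carbon, should survive.

**Compound list**
1 | 2,3,4-trimethoxyphenol | COc1ccc(O)c(OC)c1OC | starting material
2 | 4-[(E)-(2-hydroxy-3,4,5-trimethoxyphenyl)diazenyl]benzenesulfonic acid (azo dye, sodium salt in the flask) | COc1cc(/N=N/c2ccc(cc2)S(=O)(=O)O)c(O)c(OC)c1OC | intermediate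
3 | 6-amino-2,3,4-trimethoxyphenol | COc1cc(N)c(O)c(OC)c1OC | intermediate
4 | 6-diazo-2,3,4-trimethoxycyclohexa-2,4-dien-1-one | COC1=CC(=[N+]=[N-])C(=O)C(OC)=C1OC | intermediate
5 | 4-bromo-2,6-dimethoxyphenol | COc1cc(Br)cc(OC)c1O | starting material
6 | 6-(4-bromo-2,6-dimethoxyphenoxy)-2,3,4-trimethoxyphenol | COc1cc(Oc2c(OC)cc(Br)cc2OC)c(O)c(OC)c1OC | intermediate
7 | 1-(benzyloxy)-6-(4-bromo-2,6-dimethoxyphenoxy)-2,3,4-trimethoxybenzene | COc1cc(Oc2c(OC)cc(Br)cc2OC)c(OCc3ccccc3)c(OC)c1OC | intermediate
8 | 2,4,6-trimethoxyphenol | COc1cc(OC)c(O)c(OC)c1 | starting material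
9 | 2,3,4-trimethoxy-6-(2,4,6-trimethoxyphenoxy)phenol | COc1cc(OC)c(Oc2cc(OC)c(OC)c(OC)c2O)c(OC)c1 | intermediate
10 | 1-(benzyloxy)-6-{2,6-dimethoxy-4-[2,3,4-trimethoxy-6-(2,4,6-trimethoxyphenoxy)phenoxy]phenoxy}-2,3,4-trimethoxybenzene | COc1cc(OC)c(Oc2cc(OC)c(OC)c(OC)c2Oc3cc(OC)c(Oc4cc(OC)c(OC)c(OC)c4OCc5ccccc5)c(OC)c3)c(OC)c1 | intermediate
11 | 6-{2,6-dimethoxy-4-[2,3,4-trimethoxy-6-(2,4,6-trimethoxyphenoxy)phenoxy]phenoxy}-2,3,4-trimethoxyphenol | COc1cc(OC)c(Oc2cc(OC)c(OC)c(OC)c2Oc3cc(OC)c(Oc4cc(OC)c(OC)c(OC)c4O)c(OC)c3)c(OC)c1 | intermediate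
12 | 3,4,5-trimethoxyphenylboronic acid | COc1cc(cc(OC)c1OC)B(O)O | starting material
13 | 5-bromo-1,3-dimethoxy-2-(3,4,5-trimethoxyphenoxy)benzene | COc1cc(Br)cc(OC)c1Oc2cc(OC)c(OC)c(OC)c2 | intermediate
14 | hexadeca-O-methyl ether of the target | COc1cc(OC)c(Oc2cc(OC)c(OC)c(OC)c2Oc3cc(OC)c(Oc4cc(OC)c(OC)c(OC)c4Oc5cc(OC)c(Oc6cc(OC)c(OC)c(OC)c6)c(OC)c5)c(OC)c3)c(OC)c1 | intermediate
15 | CNP0218077.0 | Oc1cc(O)c(Oc2cc(O)c(O)c(O)c2Oc2cc(O)c(Oc3cc(O)c(O)c(O)c3Oc3cc(O)c(Oc4cc(O)c(O)c(O)c4)c(O)c3)c(O)c2)c(O)c1 | target

**Step count and risks**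
Total steps: 10. Longest linear sequence: 8 (steps 1, 2, 3, 4, 6, 7, 9, 10).

Steps most likely to fail:

1. Step 3. The carbenoid may be diverted into Wolff ring contraction, attack on an arene C–H, or a second insertion into the newly formed hydroxyl, or the diazide may decompose before it reaches the catalyst. The fallback is a conventional iterative Ullmann sequence that sets out from 5, 9 and 1 and comes back at 10. Bromophenol 5 would be benzylated (BnBr, K2CO3, DMF) to 2-(benzyloxy)-5-bromo-1,3-dimethoxybenzene F1. F1 would be coupled with phenol 9 (CuI, picolinic acid, K3PO4, DMSO, 100 °C) to 2-(benzyloxy)-1,3-dimethoxy-5-[2,3,4-trimethoxy-6-(2,4,6-trimethoxyphenoxy)phenoxy]benzene F2. Hydrogenolysis (H2, Pd/C) would give 2,6-dimethoxy-4-[2,3,4-trimethoxy-6-(2,4,6-trimethoxyphenoxy)phenoxy]phenol F3. Separately, 1 would be iodinated ortho to the hydroxyl (NIS, MeCN, 0 °C) to 6-iodo-2,3,4-trimethoxyphenol F4 and benzylated to 1-(benzyloxy)-6-iodo-2,3,4-trimethoxybenzene F5. Ullmann coupling of F3 with F5 (CuI, picolinic acid, K3PO4, DMSO, 110 °C) should then give 10.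

2. Step 5. The carbenoid may attack the very nucleophilic C3/C5 positions of 8 (aromatic substitution) in competition with O–H insertion. The fallback sets out from 1 and 8 and comes back at 9. The iodide 1-(benzyloxy)-6-iodo-2,3,4-trimethoxybenzene F5, made from 1 as above, would be coupled with 8 under Ullmann conditions (CuI, picolinic acid, K3PO4, DMSO, 110 °C) to 1-(benzyloxy)-2,3,4-trimethoxy-6-(2,4,6-trimethoxyphenoxy)benzene F6. Hydrogenolysis (H2, Pd/C) would then give 9.

3. Step 9. The coupling of a hindered phenoxide on a large fragment with an electron-rich bromide may stall, leading to protodebromination of 13 and oxidation of the phenol. The fallback reverses the roles of the copper partners; it sets out from 13 and comes back at 14. Miyaura borylation of 13 (B2pin2, Pd(dppf)Cl2, KOAc, dioxane, 90 °C) would give 2-[3,5-dimethoxy-4-(3,4,5-trimethoxyphenoxy)phenyl]-4,4,5,5-tetramethyl-1,3,2-dioxaborolane F7. Chan–Lam coupling of F7 with phenol 11 (Cu(OAc)2, pyridine, 4 Å MS, MeCN, O2, rt to 40 °C) should then give 14.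

**Further compounds**
F1 | step 3 | 2-(benzyloxy)-5-bromo-1,3-dimethoxybenzene | COc1cc(Br)cc(OC)c1OCc2ccccc2
F2 | step 3 | 2-(benzyloxy)-1,3-dimethoxy-5-[2,3,4-trimethoxy-6-(2,4,6-trimethoxyphenoxy)phenoxy]benzene | COc1cc(OC)c(Oc2cc(OC)c(OC)c(OC)c2Oc3cc(OC)c(OCc4ccccc4)c(OC)c3)c(OC)c1
F3 | step 3 | 2,6-dimethoxy-4-[2,3,4-trimethoxy-6-(2,4,6-trimethoxyphenoxy)phenoxy]phenol | COc1cc(OC)c(Oc2cc(OC)c(OC)c(OC)c2Oc3cc(OC)c(O)c(OC)c3)c(OC)c1
F4 | step 3 | 6-iodo-2,3,4-trimethoxyphenol | COc1cc(I)c(O)c(OC)c1OC
F5 | step 3 | 1-(benzyloxy)-6-iodo-2,3,4-trimethoxybenzene | COc1cc(I)c(OCc2ccccc2)c(OC)c1OC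
F6 | step 5 | 1-(benzyloxy)-2,3,4-trimethoxy-6-(2,4,6-trimethoxyphenoxy)benzene | COc1cc(OC)c(Oc2cc(OC)c(OC)c(OC)c2OCc3ccccc3)c(OC)c1
F7 | step 9 | 2-[3,5-dimethoxy-4-(3,4,5-trimethoxyphenoxy)phenyl]-4,4,5,5-tetramethyl-1,3,2-dioxaborolane | COc1cc(cc(OC)c1Oc2cc(OC)c(OC)c(OC)c2)B3OC(C)(C)C(C)(C)O3
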